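**Retrosynthetic overview**
1. The 4-hydroxybenzoate on O-6 and the free tertiary hydroxyl on C-4 are traced back to one temporary ring: a 2-aryl-1,3-dioxane (ring C, not in the target) spanning O-4 and O-6, whose acetal carbon is oxidised to the ester carbonyl at the end.
2. Ring B (the cycloheptene) is disconnected at C8=C9 by ring-closing metathesis of a C-1 allyl arm and a C-6 2-methylallyl arm while ring C is in place.
3. Enabling feature: O-4 and the C-6 branch are cis on ring A (cyclopentane C1–C5), so the array O4–C4–C5–C6–O6 closes to a chair dioxane cis-fused to ring A. In that chair C-7 and C-1 are both equatorial and gauche, which holds the two alkene arms (trans across C1–C5) ready for the seven-membered closure.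
4. The substituents of ring A come from an isopropyl addition to a C-4 ketone and from a three-component conjugate addition–aldol (methyl cuprate, β-allyl enone, 3-methylbut-3-enal) that sets C-1, C-5 and C-6 from the single C-2 stereocentre of a commercial 4-silyloxycyclopentenone.
5. Ring order: ring A (purchased) → ring C (temporary dioxane) → ring B (metathesis) → ring C opened to the ester.

Key step: step 8

Remark: daucane numbering is used for all intermediates (C-1 quaternary carbon, C-2 carbinol, C-4 isopropyl carbinol, C-5 ring-fusion CH, C-6 acyloxy carbon, C8=C9 alkene); α is the face of H-5 and of the C-2 oxygen, β the face of the C-1 methyl.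

Step 1
Reactants: 1 (S)-4-(tert-butyldimethylsilyloxy)cyclopent-2-en-1-one
Product: 2 (3S,4S)-3-allyl-4-(tert-butyldimethylsilyloxy)-1-(trimethylsilyloxy)cyclopent-1-ene
Conditions: CH2=CHCH2MgBr, CuBr·SMe2 (1.1 equiv), TMSCl, THF, −78 °C; Et3N, then aq NaHCO3
Reagents that add atoms: allylmagnesium bromide (C=CC[Mg]Br); chlorotrimethylsilane (C[Si](C)(C)Cl)
Why: Conjugate addition of an allylcopper reagent activated by TMSCl should deliver allyl to C-1 anti to the C-2 silyloxy group (this centre is erased in step 2) while the enolate oxygen is silylated in situ, which fixes the C4=C5 enol ether needed for the dehydrogenation.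

Step 2
Reactants: 2 (3S,4S)-3-allyl-4-(tert-butyldimethylsilyloxy)-1-(trimethylsilyloxy)cyclopent-1-ene
Product: 3 (S)-3-allyl-4-(tert-butyldimethylsilyloxy)cyclopent-2-en-1-one
Conditions: Pd(OAc)2 (1.05 equiv), MeCN, rt
Reagents that add atoms: none
Why: Saegusa–Ito oxidation: palladation of the silyl enol ether at C-5 and β-hydride elimination of the only β-hydrogen (H-1) should give the β-allyl enone with the C-2 stereocentre untouched.

Step 3
Reactants: 4 3-methylbut-3-en-1-ol
Product: 5 3-methylbut-3-enal
Conditions: Dess–Martin periodinane, pyridine, CH2Cl2, 0 °C; filtered through silica and used at once as a solution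
Reagents that add atoms: none
Why: Dess–Martin oxidation of the primary homoallylic alcohol under buffered, near-neutral conditions should give the β,γ-unsaturated aldehyde without isomerisation into conjugation.

Step 4
Reactants: 3 (S)-3-allyl-4-(tert-butyldimethylsilyloxy)cyclopent-2-en-1-one; 5 3-methylbut-3-enal
Product: 7 (2S,3R,4S)-3-allyl-4-(tert-butyldimethylsilyloxy)-2-[(1S)-1-hydroxy-3-methylbut-3-en-1-yl]-3-methylcyclopentan-1-one, via lithium enolate 6 (not isolated)
Conditions: Me2CuLi, Et2O, −78 to −20 °C; then 5, −78 °C; aq NH4Cl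
Reagents that add atoms: lithium dimethylcuprate ([Li+].C[Cu-]C)
Why: Tandem conjugate addition–aldol (three-component coupling): the cuprate should add methyl to C-1 anti to the C-2 silyloxy group, and the regiodefined C-5 enolate should then add to the aldehyde on the β face (anti to the C-1 allyl and C-2 silyloxy groups) through a chair Zimmerman–Traxler transition state with both large groups equatorial, which gives the 5,6-anti aldol.

Step 5
Reactants: 7 (2S,3R,4S)-3-allyl-4-(tert-butyldimethylsilyloxy)-2-[(1S)-1-hydroxy-3-methylbut-3-en-1-yl]-3-methylcyclopentan-1-one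
Product: 8 (2S,3R,4S)-3-allyl-4-(tert-butyldimethylsilyloxy)-3-methyl-2-[(1S)-3-methyl-1-(triethylsilyloxy)but-3-en-1-yl]cyclopentan-1-one
Conditions: TESOTf, 2,6-lutidine, CH2Cl2, −78 °C
Reagents that add atoms: triethylsilyl trifluoromethanesulfonate (CC[Si](CC)(CC)OS(=O)(=O)C(F)(F)F)
Why: Silylation of the secondary aldol hydroxyl at low temperature should block retro-aldol and chelation pathways and enlarge the C-5 substituent for the next addition; no stereocentre is touched.

Step 6
Reactants: 8 (2S,3R,4S)-3-allyl-4-(tert-butyldimethylsilyloxy)-3-methyl-2-[(1S)-3-methyl-1-(triethylsilyloxy)but-3-en-1-yl]cyclopentan-1-one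
Product: 9 (1R,2S,3R,4S)-3-allyl-4-(tert-butyldimethylsilyloxy)-3-methyl-2-[(1S)-3-methyl-1-(triethylsilyloxy)but-3-en-1-yl]-1-(propan-2-yl)cyclopentan-1-ol
Conditions: i-PrMgCl, CeCl3, THF, −78 to 0 °C; aq NH4Cl
Reagents that add atoms: isopropylmagnesium chloride (CC(C)[Mg]Cl)
Why: Organocerium 1,2-addition to the enolisable β-silyloxy ketone: the weakly basic reagent should attack C-4 from the α face, anti to the bulky adjacent C-5 side chain, which places isopropyl α and the new hydroxyl β, cis to C-6.

Step 7
Reactants: 9 (1R,2S,3R,4S)-3-allyl-4-(tert-butyldimethylsilyloxy)-3-methyl-2-[(1S)-3-methyl-1-(triethylsilyloxy)but-3-en-1-yl]-1-(propan-2-yl)cyclopentan-1-ol; 10 4-(tert-butyldimethylsilyloxy)benzaldehyde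
Product: 12 O-4/O-6 4-(tert-butyldimethylsilyloxy)benzylidene acetal of the triene diol (aryl equatorial; acetal H cis to H-6), via diol 11 (not isolated)
Conditions: PPTS, MeOH, 0 °C to rt; evaporate; then 10, PPTS (cat.), MgSO4, CH2Cl2, rt
Reagents that add atoms: none
Why: Mild methanolysis should remove only the triethylsilyl ether, and thermodynamic acetalisation of the cis-related O-4/O-6 diol should then close the chair dioxane with the aryl group equatorial; PPTS is too weak an acid to ionise the tertiary alcohol or to drive Prins-type attack of the methallyl alkene on the stabilised oxocarbenium ion.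

Step 8
Reactants: 12 O-4/O-6 4-(tert-butyldimethylsilyloxy)benzylidene acetal of the triene diol
Product: 13 tricyclic acetal (ring A cyclopentane, ring B cycloheptene with C8=C9, ring C dioxane; C-2 OTBS)
Conditions: second-generation Grubbs catalyst [RuCl2(=CHPh)(PCy3)(H2IMes)] (5 mol %), CH2Cl2 (5 mM), 40 °C
Reagents that add atoms: none
Why: The ruthenium benzylidene should initiate at the monosubstituted allyl alkene on C-1; the resulting C-9 alkylidene then undergoes [2+2] cycloaddition with the 1,1-disubstituted C-8 alkene, and cycloreversion of the ruthenacyclobutane releases ethene and forms C8=C9. The closest known reaction type is ring-closing olefin metathesis to trisubstituted cycloheptenes on trans-1,2-disubstituted cyclopentanes, here run on a substrate that carries a temporary dioxane tether. The ring closed is the seven-membered carbocycle (ring B), closed by ring-closing metathesis to an endocyclic alkene, trans-fused to ring A across C1–C5 and to the dioxane across C5–C6. No new stereocentre is formed: the alkene can only be Z inside the seven-membered ring, and the trans ring fusion is inherited from C-1 and C-5. The step needs cyclisation to outrun oligomerisation and must spare the tertiary and homoallylic oxygen functions; the dioxane chair fixes C-7 equatorial and gauche to C-1 (the one C5–C6 rotamer from which ring B can close) and masks both hydroxyls, and high dilution does the rest. The tether is not wasted, because its acetal carbon becomes the ester carbonyl in step 9.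

Step 9
Reactants: 13 tricyclic acetal
Product: 15 bis(tert-butyldimethylsilyl) ether of the target (C-2 O-TBS and aryl O-TBS; C-4 OH free), via hemi-orthoester 14 (not isolated)
Conditions: DDQ, CH2Cl2/pH 7 phosphate buffer (10:1), 0 °C to rt
Reagents that add atoms: water (O)
Why: Oxidative acetal-to-hydroxy-ester opening as known for 4-alkoxybenzylidene acetals: hydride abstraction by DDQ should give a dioxocarbenium ion that water traps as the hemi-orthoester, which should collapse by cleavage of the bond to the more basic tertiary O-4 (any O-4 ester is expected to relay to the secondary O-6 by 1,3-acyl shift), leaving the C-6 benzoate and the free C-4 alcohol.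

Step 10
Reactants: 15 bis(tert-butyldimethylsilyl) ether of the target
Product: 16 (1S,3R,3aS,4S,8aR)-1,3-dihydroxy-6,8a-dimethyl-3-(propan-2-yl)-1,2,3,3a,4,5,8,8a-octahydroazulen-4-yl 4-hydroxybenzoate
Conditions: HF·pyridine, pyridine, THF, 0 °C to rt
Reagents that add atoms: none
Why: Fluoride-mediated desilylation should cleave the aryl and the hindered secondary alkyl silyl ethers under buffered conditions that leave the benzoate, the tertiary alcohol and the trisubstituted alkene untouched.

**Compound list**
1 | (S)-4-(tert-butyldimethylsilyloxy)cyclopent-2-en-1-one | O=C1C=C[C@@H](O[Si](C)(C)C(C)(C)C)C1 | starting material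
2 | (3S,4S)-3-allyl-4-(tert-butyldimethylsilyloxy)-1-(trimethylsilyloxy)cyclopent-1-ene (allyl trans to OTBS) | C=CC[C@H]1C=C(O[Si](C)(C)C)C[C@@H]1O[Si](C)(C)C(C)(C)C | intermediate
3 | (S)-3-allyl-4-(tert-butyldimethylsilyloxy)cyclopent-2-en-1-one | C=CCC1=CC(=O)C[C@@H]1O[Si](C)(C)C(C)(C)C | intermediate
4 | 3-methylbut-3-en-1-ol | CC(=C)CCO | starting material
5 | 3-methylbut-3-enal | CC(=C)CC=O | intermediate
6 | lithium (3R,4S)-3-allyl-4-(tert-butyldimethylsilyloxy)-3-methylcyclopent-1-en-1-olate (methyl trans to OTBS) | C=CC[C@]1(C)C=C(O[Li])C[C@@H]1O[Si](C)(C)C(C)(C)C | intermediate (not isolated)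
7 | (2S,3R,4S)-3-allyl-4-(tert-butyldimethylsilyloxy)-2-[(1S)-1-hydroxy-3-methylbut-3-en-1-yl]-3-methylcyclopentan-1-one | C=CC[C@]1(C)[C@@H]([C@@H](O)CC(C)=C)C(=O)C[C@@H]1O[Si](C)(C)C(C)(C)C | intermediate
8 | (2S,3R,4S)-3-allyl-4-(tert-butyldimethylsilyloxy)-3-methyl-2-[(1S)-3-methyl-1-(triethylsilyloxy)but-3-en-1-yl]cyclopentan-1-one | C=CC[C@]1(C)[C@@H]([C@@H](O[Si](CC)(CC)CC)CC(C)=C)C(=O)C[C@@H]1O[Si](C)(C)C(C)(C)C | intermediate
9 | (1R,2S,3R,4S)-3-allyl-4-(tert-butyldimethylsilyloxy)-3-methyl-2-[(1S)-3-methyl-1-(triethylsilyloxy)but-3-en-1-yl]-1-(propan-2-yl)cyclopentan-1-ol | C=CC[C@]1(C)[C@@H]([C@@H](O[Si](CC)(CC)CC)CC(C)=C)[C@](O)(C(C)C)C[C@@H]1O[Si](C)(C)C(C)(C)C | intermediate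
10 | 4-(tert-butyldimethylsilyloxy)benzaldehyde | O=Cc1ccc(O[Si](C)(C)C(C)(C)C)cc1 | starting material
11 | (1R,2S,3R,4S)-3-allyl-4-(tert-butyldimethylsilyloxy)-2-[(1S)-1-hydroxy-3-methylbut-3-en-1-yl]-3-methyl-1-(propan-2-yl)cyclopentan-1-ol | C=CC[C@]1(C)[C@@H]([C@@H](O)CC(C)=C)[C@](O)(C(C)C)C[C@@H]1O[Si](C)(C)C(C)(C)C | intermediate (not isolated)
12 | 2-aryl-1,3-dioxane spanning O-4 and O-6 of 11, cis-fused to ring A; aryl = 4-(tert-butyldimethylsilyloxy)phenyl, equatorial, acetal H cis to H-6; C-1 allyl, C-6 2-methylallyl, C-2 OTBS | C=CC[C@]1(C)[C@H]2[C@H](CC(C)=C)O[C@H](c3ccc(O[Si](C)(C)C(C)(C)C)cc3)O[C@@]2(C(C)C)C[C@@H]1O[Si](C)(C)C(C)(C)C | intermediate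
13 | tricyclic acetal: trans-fused hydroazulene (C8=C9) carrying the O-4/O-6 arylidene dioxane and C-2 OTBS | CC1=CC[C@]2(C)[C@H]3[C@H](C1)O[C@H](c4ccc(O[Si](C)(C)C(C)(C)C)cc4)O[C@@]3(C(C)C)C[C@@H]2O[Si](C)(C)C(C)(C)C | intermediate
14 | hemi-orthoester of 13 (2-aryl-2-hydroxy-1,3-dioxane; configuration at the orthoester carbon not defined) | CC1=CC[C@]2(C)[C@H]3[C@H](C1)OC(O)(c4ccc(O[Si](C)(C)C(C)(C)C)cc4)O[C@@]3(C(C)C)C[C@@H]2O[Si](C)(C)C(C)(C)C | intermediate (not isolated)
15 | bis(tert-butyldimethylsilyl) ether of the target (C-2 O-TBS, aryl O-TBS) | CC1=CC[C@]2(C)[C@@H]([C@@H](OC(=O)c3ccc(O[Si](C)(C)C(C)(C)C)cc3)C1)[C@](O)(C(C)C)C[C@@H]2O[Si](C)(C)C(C)(C)C | intermediate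
16 | (1S,3R,3aS,4S,8aR)-1,3-dihydroxy-6,8a-dimethyl-3-(propan-2-yl)-1,2,3,3a,4,5,8,8a-octahydroazulen-4-yl 4-hydroxybenzoate | CC1=CC[C@]2(C)[C@@H]([C@@H](OC(=O)c3ccc(O)cc3)C1)[C@](O)(C(C)C)C[C@@H]2O | target

**Step count and risks**

Total step count: 10 (9 on the main line plus the preparation of aldehyde 5).
Longest linear sequence: 9 steps (1 to 16 through steps 1, 2 and 4–10).

Steps most likely to fail:

1. Step 6. The facial selectivity of the isopropyl transfer may be eroded, because the 1,3-disposed C-1 allyl and C-2 silyloxy groups on the α face oppose the 1,2-induction from the C-5 side chain; the hindered secondary organometallic may also enolise the ketone or reduce it by β-hydride transfer. The fallback changes the order of ring formation so that a rigid bicycle controls C-4. Setting out from 8, ring-closing metathesis with the same ruthenium catalyst would give the trans-fused hydroazulenone F2. In F2 the C-1 methyl is axial on the β face of ring A and 1,3 to the carbonyl, so isopropylcerium dichloride should add from the α face to give the tertiary alcohol F3. Methanolysis of the triethylsilyl ether (PPTS, MeOH) would give the bicyclic diol F4, and acetalisation of F4 with 10 (PPTS, MgSO4) comes back to the route at 13.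

2. Step 4. Proton transfer from the enolisable β,γ-unsaturated aldehyde to the hindered enolate would return the simple methyl adduct; the aldehyde may also isomerise into conjugation, and retro-aldol equilibration of the lithium aldolate may erode the C-5/C-6 relationship. The fallback replaces the basic one-pot enolate trapping by an isolated enol silane and a Lewis-acid aldol. Setting out from 3, Me2CuLi in the presence of TMSCl would give the silyl enol ether F1, which is isolated. Its Mukaiyama aldol reaction with 5 (BF3·OEt2, CH2Cl2, −78 °C) involves no basic species and should again engage the face of C-5 anti to the C-1 allyl group; after separation of any C-6 epimer it comes back to the route at 7.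

3. Step 9. The hemi-orthoester may collapse with the wrong regiochemistry or the acyl relay may stay incomplete (ester left on the tertiary O-4); hydride abstraction from the silyloxy-substituted arylidene acetal may be slow, and allylic oxidation next to C8=C9 may compete. The same fallback also covers a failure of the acetalisation in step 7. It drops the acetal and introduces the ester before ring closure. Setting out from 11, isolated after the methanolysis stage of step 7, Steglich esterification of its only secondary hydroxyl with 4-(tert-butyldimethylsilyloxy)benzoic acid (EDC·HCl, DMAP, CH2Cl2) would give the triene ester F5. Ring-closing metathesis of F5 (same catalyst, CH2Cl2, 40 °C) comes back to the route at 15.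

**Further compounds**
F1 | step 4 | (3R,4S)-3-allyl-4-(tert-butyldimethylsilyloxy)-3-methyl-1-(trimethylsilyloxy)cyclopent-1-ene | C=CC[C@]1(C)C=C(O[Si](C)(C)C)C[C@@H]1O[Si](C)(C)C(C)(C)C
F2 | step 6 | trans-fused hydroazulen-4-one (daucane numbering) with C8=C9, C-6 O-TES and C-2 O-TBS | CC1=CC[C@]2(C)[C@@H]([C@@H](O[Si](CC)(CC)CC)C1)C(=O)C[C@@H]2O[Si](C)(C)C(C)(C)C
F3 | step 6 | bicyclic tertiary alcohol: C-4 β-OH and α-isopropyl, C-6 O-TES, C-2 O-TBS | CC1=CC[C@]2(C)[C@@H]([C@@H](O[Si](CC)(CC)CC)C1)[C@](O)(C(C)C)C[C@@H]2O[Si](C)(C)C(C)(C)C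
F4 | step 6 | bicyclic 4,6-diol with C-2 O-TBS | CC1=CC[C@]2(C)[C@@H]([C@@H](O)C1)[C@](O)(C(C)C)C[C@@H]2O[Si](C)(C)C(C)(C)C
F5 | step 9 | 4-(tert-butyldimethylsilyloxy)benzoate of the C-6 hydroxyl of diol 11 (monocyclic triene ester) | C=CC[C@]1(C)[C@@H]([C@@H](OC(=O)c2ccc(O[Si](C)(C)C(C)(C)C)cc2)CC(C)=C)[C@](O)(C(C)C)C[C@@H]1O[Si](C)(C)C(C)(C)C
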